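The plan disconnects the upper pyran ring (O1–C2–C3–C4–C4a–C8a) at C4–C4a. C4 is doubly benzylic, lying between the upper phloroglucinol ring and C6' of the lower gallocatechin ring, with a trans oxygen on C3. The key step ionises a C3–C4 epoxide at C4, a cation stabilised by the 5'- and 7'-oxygens and O1' of the lower ring, and the O1-tethered upper A ring closes the ring by Friedel–Crafts attack. One operation forms C4–C4a, fixes C4 trans to O3 whatever the configuration of the epoxide carbon, and frees O3 for the gallate. The precursor is an acyclic aryl ether of a chalcone-derived epoxy alcohol bearing bromine-capped, benzylated (+)-gallocatechin.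

Key step: step 9

Assumption: (+)-gallocatechin (1), 3',4',5'-trihydroxyacetophenone (7), 3,5-bis(benzyloxy)phenol (12) and 3,4,5-tris(benzyloxy)benzoic acid (16) are bought.
Remark: LU = the (2R,3S)-3,5,7-tris(benzyloxy)-8-bromo-2-[3,4,5-tris(benzyloxy)phenyl]chroman-6-yl group; ArB = 3,4,5-tris(benzyloxy)phenyl.
Remark: the upper C4 is 4β (3,4-trans) throughout; its CIP descriptor is R in the brominated, benzylated compounds 15 and 17 and S in 18 only because bromine and benzyl change the ligand ranks.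

Step 1
Reactants: 1 (+)-gallocatechin
Product: 3 hexa-O-benzyl-(+)-gallocatechin, via penta-O-benzyl ether 2 (not isolated)
Conditions: BnBr, K2CO3, DMF, 0 °C to rt, Ar; then NaH, 0 °C to rt
Reagents that add atoms: benzyl bromide, BrCc1ccccc1
Why: Williamson etherification, first of the five phenols (K2CO3) and then of the secondary 3-OH (NaH); no stereocentre is touched, since C2 epimerisation needs a free 4'-phenoxide, which is benzylated in the first stage.

Step 2
Reactants: 3 hexa-O-benzyl-(+)-gallocatechin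
Product: 4 8-bromo-hexa-O-benzyl-(+)-gallocatechin
Conditions: NBS (1.0 equiv), CH2Cl2, −78 to 0 °C
Reagents that add atoms: N-bromosuccinimide, O=C1CCC(=O)N1Br
Why: Electrophilic aromatic bromination goes to C8, the more accessible A-ring position of 5,7-dialkoxyflavans; the bromine caps C8 so that the next C–C bond must form at C6.

Step 3
Reactants: 4 8-bromo-hexa-O-benzyl-(+)-gallocatechin
Product: 6 8-bromo-hexa-O-benzyl-(+)-gallocatechin-6-carbaldehyde, via iminium chloride 5 (not isolated)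
Conditions: POCl3, DMF, 0 to 70 °C; then aq. NaOAc
Reagents that add atoms: N,N-dimethylformamide, CN(C)C=O; water, O
Why: Vilsmeier–Haack formylation at C6, the only open position of the phloroglucinol-type ring, which three oxygens make far more nucleophilic than the pyrogallol B ring; benzyl ethers are stable to the chloroiminium reagent.

Step 4
Reactants: 7 3',4',5'-trihydroxyacetophenone
Product: 8 3',4',5'-tris(benzyloxy)acetophenone
Conditions: BnBr, K2CO3, DMF, 60 °C, Ar
Reagents that add atoms: benzyl bromide, BrCc1ccccc1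
Why: Williamson etherification of three phenols; the methyl ketone is untouched by carbonate.

Step 5
Reactants: 6 8-bromo-hexa-O-benzyl-(+)-gallocatechin-6-carbaldehyde; 8 3',4',5'-tris(benzyloxy)acetophenone
Product: 9 (E)-3-(LU)-1-(ArB)prop-2-en-1-one
Conditions: KOH, EtOH/THF, rt to 40 °C
Reagents that add atoms: none
Why: Claisen–Schmidt condensation: the enolate of 8 adds to the non-enolisable aldehyde 6 and the aldol dehydrates to the conjugated E-enone, the thermodynamic isomer.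

Step 6
Reactants: 9 (E)-3-(LU)-1-(ArB)prop-2-en-1-one
Product: 10 [(2R,3S)-3-(LU)oxiran-2-yl](ArB)methanone
Conditions: poly-L-leucine, urea·H2O2, DBU, THF, rt
Reagents that add atoms: urea–hydrogen peroxide, NC(N)=O.OO
Why: Juliá–Colonna epoxidation (Weitz–Scheffer addition of hydroperoxide within the peptide helix); poly-L-leucine should give the trans-(αR,βS) epoxide as it does with chalcone itself, so the catalyst, not the remote lower-unit stereocentres, sets the future C3.

Step 7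
Reactants: 10 [(2R,3S)-3-(LU)oxiran-2-yl](ArB)methanone
Product: 11 (S)-[(2S,3S)-3-(LU)oxiran-2-yl](ArB)methanol
Conditions: Zn(BH4)2, Et2O/CH2Cl2, −40 to −20 °C; aq. NH4Cl
Reagents that add atoms: none
Why: Chelation-controlled reduction of an α,β-epoxy ketone: zinc bridges the carbonyl and epoxide oxygens and hydride enters anti to the epoxide C–C bond, which should give the erythro (S)-carbinol.

Step 8
Reactants: 11 (S)-[(2S,3S)-3-(LU)oxiran-2-yl](ArB)methanol; 12 3,5-bis(benzyloxy)phenol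
Product: 13 (2R,3S)-2-[(R)-[3,5-bis(benzyloxy)phenoxy](ArB)methyl]-3-(LU)oxirane
Conditions: PPh3, DIAD, toluene, 0 °C to rt; chromatography on Et3N-deactivated silica
Reagents that add atoms: none
Why: Mitsunobu etherification: SN2 attack of the phenoxide on the oxyphosphonium inverts the carbinol, turning erythro into threo and setting the future C2 as R, under neutral conditions that spare the acid-labile epoxide.

Step 9
Reactants: 13 (2R,3S)-2-[(R)-[3,5-bis(benzyloxy)phenoxy](ArB)methyl]-3-(LU)oxirane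
Product: 15 (2R,3R,4R)-5,7-bis(benzyloxy)-4-(LU)-2-(ArB)chroman-3-ol, via benzylic cation 14 (not isolated)
Conditions: BF3·OEt2 (0.2 equiv), CH2Cl2 (0.005 M), −78 to −40 °C; Et3N quench
Reagents that add atoms: none
Why: BF3 on the epoxide oxygen ionises the C4–O bond, because the C4 cation is benzylic to the lower ring with 5'-OBn, 7'-OBn and O1' ortho, ortho and para to C6' (cation 14); the tethered 3,5-bis(benzyloxy)phenoxy ring then attacks C4 through its carbon ortho to O1 (future C4a), and loss of the arene proton leaves the former epoxide oxygen as 3-OH. The closest known reaction is the intramolecular Friedel–Crafts epoxy–arene cyclisation of aryl 3-arylglycidyl ethers to trans-4-arylchroman-3-ols. The ring O1–C2–C3–C4–C4a–C8a closes in the 6-endo mode at the distal, benzylic epoxide carbon. C2 and C3 are carried in from 13; C4 is set here, by anti opening of the trans-epoxide or, if the cation is free, by attack on the conformer with H3 eclipsing the aryl plane (allylic 1,3-strain with the ortho benzyloxy groups), in which the tether through C2 can reach only the face opposite O3, so both paths should give 3,4-trans (4β) and any C4 epimer of 13 is funnelled to the same product. The step needs C-arylation by the A ring to beat the 1,2-hydride shift (Meinwald ketone), attack by the B ring (indane) and intermolecular alkylation; this rests on the much higher nucleophilicity of the phloroglucinol-type ring, a six-membered chair transition state, catalytic acid, low temperature and high dilution.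

Step 10
Reactants: 15 (2R,3R,4R)-5,7-bis(benzyloxy)-4-(LU)-2-(ArB)chroman-3-ol; 16 3,4,5-tris(benzyloxy)benzoic acid
Product: 17 3-O-[3,4,5-tris(benzyloxy)benzoyl] ester of 15
Conditions: DCC, DMAP, CH2Cl2, rt
Reagents that add atoms: none
Why: Steglich esterification of the only free hydroxyl, the axial 3-OH, with retention; DMAP acyl transfer copes with the hindered secondary alcohol.

Step 11
Reactants: 17 3-O-[3,4,5-tris(benzyloxy)benzoyl] ester of 15
Product: 18 epigallocatechin-3-O-gallate-(4β→6)-gallocatechin (CNP0271447.2)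
Conditions: H2 (1 atm), 20% Pd(OH)2/C, Et3N, THF/MeOH/H2O, rt; Sephadex LH-20, lyophilise under Ar
Reagents that add atoms: none
Why: Hydrogenolysis should remove all fourteen benzyl ethers and the C8' bromine in one operation, with triethylamine taking up HBr so that the acid-labile C4–C6' bond survives; no stereocentre is touched.

Compound list
1 | (+)-gallocatechin, (2R,3S)-2-(3,4,5-trihydroxyphenyl)chromane-3,5,7-triol | O[C@H]1Cc2c(O)cc(O)cc2O[C@@H]1c1cc(O)c(O)c(O)c1 | starting material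
2 | 5,7,3',4',5'-penta-O-benzyl-(+)-gallocatechin (3-OH free) | O[C@H]1Cc2c(OCc3ccccc3)cc(OCc3ccccc3)cc2O[C@@H]1c1cc(OCc2ccccc2)c(OCc2ccccc2)c(OCc2ccccc2)c1 | intermediate
3 | hexa-O-benzyl-(+)-gallocatechin, (2R,3S)-3,5,7-tris(benzyloxy)-2-[3,4,5-tris(benzyloxy)phenyl]chromane | C(c1ccccc1)O[C@H]1Cc2c(OCc3ccccc3)cc(OCc3ccccc3)cc2O[C@@H]1c1cc(OCc2ccccc2)c(OCc2ccccc2)c(OCc2ccccc2)c1 | intermediate
4 | 8-bromo-hexa-O-benzyl-(+)-gallocatechin | C(c1ccccc1)O[C@H]1Cc2c(OCc3ccccc3)cc(OCc3ccccc3)c(Br)c2O[C@@H]1c1cc(OCc2ccccc2)c(OCc2ccccc2)c(OCc2ccccc2)c1 | intermediate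
5 | C6 N,N-dimethyliminium chloride of 4 | C(c1ccccc1)O[C@H]1Cc2c(OCc3ccccc3)c(C=[N+](C)C)c(OCc3ccccc3)c(Br)c2O[C@@H]1c1cc(OCc2ccccc2)c(OCc2ccccc2)c(OCc2ccccc2)c1.[Cl-] | intermediate
6 | 8-bromo-hexa-O-benzyl-(+)-gallocatechin-6-carbaldehyde | C(c1ccccc1)O[C@H]1Cc2c(OCc3ccccc3)c(C=O)c(OCc3ccccc3)c(Br)c2O[C@@H]1c1cc(OCc2ccccc2)c(OCc2ccccc2)c(OCc2ccccc2)c1 | intermediate
7 | 3',4',5'-trihydroxyacetophenone | CC(=O)c1cc(O)c(O)c(O)c1 | starting material
8 | 3',4',5'-tris(benzyloxy)acetophenone | CC(=O)c1cc(OCc2ccccc2)c(OCc2ccccc2)c(OCc2ccccc2)c1 | intermediate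
9 | (E)-3-(LU)-1-(ArB)prop-2-en-1-one | O=C(c1cc(OCc2ccccc2)c(OCc2ccccc2)c(OCc2ccccc2)c1)/C=C/c1c(OCc2ccccc2)c2C[C@H](OCc3ccccc3)[C@@H](c3cc(OCc4ccccc4)c(OCc4ccccc4)c(OCc4ccccc4)c3)Oc2c(Br)c1OCc1ccccc1 | intermediate
10 | [(2R,3S)-3-(LU)oxiran-2-yl](ArB)methanone, trans | O=C(c1cc(OCc2ccccc2)c(OCc2ccccc2)c(OCc2ccccc2)c1)[C@@H]1O[C@H]1c1c(OCc2ccccc2)c2C[C@H](OCc3ccccc3)[C@@H](c3cc(OCc4ccccc4)c(OCc4ccccc4)c(OCc4ccccc4)c3)Oc2c(Br)c1OCc1ccccc1 | intermediate
11 | (S)-[(2S,3S)-3-(LU)oxiran-2-yl](ArB)methanol, erythro | O[C@@H](c1cc(OCc2ccccc2)c(OCc2ccccc2)c(OCc2ccccc2)c1)[C@@H]1O[C@H]1c1c(OCc2ccccc2)c2C[C@H](OCc3ccccc3)[C@@H](c3cc(OCc4ccccc4)c(OCc4ccccc4)c(OCc4ccccc4)c3)Oc2c(Br)c1OCc1ccccc1 | intermediate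
12 | 3,5-bis(benzyloxy)phenol | Oc1cc(OCc2ccccc2)cc(OCc2ccccc2)c1 | starting material
13 | (2R,3S)-2-[(R)-[3,5-bis(benzyloxy)phenoxy](ArB)methyl]-3-(LU)oxirane, threo ether of the trans-epoxide | c1ccccc1COc1cc(OCc2ccccc2)cc(c1)O[C@H](c1cc(OCc2ccccc2)c(OCc2ccccc2)c(OCc2ccccc2)c1)[C@@H]1O[C@H]1c1c(OCc2ccccc2)c2C[C@H](OCc3ccccc3)[C@@H](c3cc(OCc4ccccc4)c(OCc4ccccc4)c(OCc4ccccc4)c3)Oc2c(Br)c1OCc1ccccc1 | intermediate
14 | C4 benzylic cation of 13 with BF3-bound C3 alkoxide | c1ccccc1COc1cc(OCc2ccccc2)cc(c1)O[C@H](c1cc(OCc2ccccc2)c(OCc2ccccc2)c(OCc2ccccc2)c1)[C@H](O[B-](F)(F)F)[CH+]c1c(OCc2ccccc2)c2C[C@H](OCc3ccccc3)[C@@H](c3cc(OCc4ccccc4)c(OCc4ccccc4)c(OCc4ccccc4)c3)Oc2c(Br)c1OCc1ccccc1 | intermediate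
15 | (2R,3R,4R)-5,7-bis(benzyloxy)-4-(LU)-2-(ArB)chroman-3-ol, 2,3-cis, 3,4-trans | O[C@@H]1[C@@H](c2c(OCc3ccccc3)c3C[C@H](OCc4ccccc4)[C@@H](c4cc(OCc5ccccc5)c(OCc5ccccc5)c(OCc5ccccc5)c4)Oc3c(Br)c2OCc2ccccc2)c2c(OCc3ccccc3)cc(OCc3ccccc3)cc2O[C@@H]1c1cc(OCc2ccccc2)c(OCc2ccccc2)c(OCc2ccccc2)c1 | intermediate
16 | 3,4,5-tris(benzyloxy)benzoic acid | O=C(O)c1cc(OCc2ccccc2)c(OCc2ccccc2)c(OCc2ccccc2)c1 | starting material
17 | 3-O-[3,4,5-tris(benzyloxy)benzoyl] ester of 15 | O=C(O[C@@H]1[C@@H](c2c(OCc3ccccc3)c3C[C@H](OCc4ccccc4)[C@@H](c4cc(OCc5ccccc5)c(OCc5ccccc5)c(OCc5ccccc5)c4)Oc3c(Br)c2OCc2ccccc2)c2c(OCc3ccccc3)cc(OCc3ccccc3)cc2O[C@@H]1c1cc(OCc2ccccc2)c(OCc2ccccc2)c(OCc2ccccc2)c1)c1cc(OCc2ccccc2)c(OCc2ccccc2)c(OCc2ccccc2)c1 | intermediate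
18 | epigallocatechin-3-O-gallate-(4β→6)-gallocatechin; upper unit 2R,3R,4S, lower unit 2R,3S | O=C(O[C@@H]1[C@@H](c2c(O)cc3c(c2O)C[C@H](O)[C@@H](c2cc(O)c(O)c(O)c2)O3)c2c(O)cc(O)cc2O[C@@H]1c1cc(O)c(O)c(O)c1)c1cc(O)c(O)c(O)c1 | target

Total step count: 11. Longest linear sequence: 10 steps (1, 2, 3, 5, 6, 7, 8, 9, 10, 11).

Steps most likely to fail

Step 9 (ring closure). The free C4 cation may undergo a 1,2-hydride shift from C3 (Meinwald rearrangement to the C3 ketone), or the Lewis acid may cause decomposition faster than the ring closes. The fallback sets out from 13. The epoxide is opened at the benzylic carbon with thiophenol (PhSH, Et3N, MeOH/THF, 50 °C) to the (1R,2S,3R)-3-phenylsulfanyl-propan-2-ol F1; the configuration at the sulfur-bearing carbon does not matter. Its hydroxyl is esterified with 16 (DCC, DMAP) to the gallate F2. A thiophile (AgBF4, 2,6-di-tert-butyl-4-methylpyridine, CH2Cl2, −40 °C) then generates the C4 cation under non-protic conditions. The gallate carbonyl holds it as a 1,3-dioxolan-2-ylium ion, which blocks the hydride shift and the face syn to O3, so the tethered A ring should close the same ring trans to O3. This route comes back at 17, with the gallate already in place.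

Step 6 (epoxidation). Hydroperoxide addition to the hindered, electron-rich (push–pull) β-carbon may be slow, and the facial selectivity of the peptide catalyst may be poor with a 2,6-disubstituted β-aryl group. The fallback sets out from 9. Luche reduction (NaBH4, CeCl3, MeOH/THF) gives the allylic alcohol F3 as both carbinol epimers. Sharpless epoxidation under kinetic-resolution conditions (Ti(OiPr)4, L-(+)-diisopropyl tartrate, TBHP, 4 Å sieves, CH2Cl2, −20 °C) should epoxidise only the matching epimer, from the face fixed by the tartrate and with erythro selectivity. This route comes back at 11 and bypasses 10. The unreacted epimer can be re-oxidised to 9 with MnO2.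

Step 8 (etherification). The activated, electron-rich benzylic oxyphosphonium may ionise (partial SN1, incomplete inversion), or elimination may win over substitution by the bulky phenol. The fallback sets out from 11. The carbinol is inverted with a small, acidic partner (4-nitrobenzoic acid, PPh3, DIAD) to the inverted 4-nitrobenzoate F4, and methanolysis (K2CO3, MeOH, 0 °C) gives the threo (R)-carbinol F5. The aryl–oxygen bond is then formed with retention at carbon by palladium-catalysed C–O coupling with 1-bromo-3,5-bis(benzyloxy)benzene (RockPhos Pd G3, Cs2CO3, toluene, 80 °C); the doubly ortho-substituted C8' bromide should be spared. This route comes back at 13.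

Further compounds
F1 | step 9 | (1R,2S,3R)-1-[3,5-bis(benzyloxy)phenoxy]-3-(LU)-3-(phenylsulfanyl)-1-(ArB)propan-2-ol | c1ccccc1COc1cc(OCc2ccccc2)cc(c1)O[C@H](c1cc(OCc2ccccc2)c(OCc2ccccc2)c(OCc2ccccc2)c1)[C@H](O)[C@H](Sc1ccccc1)c1c(OCc2ccccc2)c2C[C@H](OCc3ccccc3)[C@@H](c3cc(OCc4ccccc4)c(OCc4ccccc4)c(OCc4ccccc4)c3)Oc2c(Br)c1OCc1ccccc1
F2 | step 9 | 2-O-[3,4,5-tris(benzyloxy)benzoyl] ester of F1 | c1ccccc1COc1cc(OCc2ccccc2)cc(c1)O[C@H](c1cc(OCc2ccccc2)c(OCc2ccccc2)c(OCc2ccccc2)c1)[C@H](OC(=O)c1cc(OCc2ccccc2)c(OCc2ccccc2)c(OCc2ccccc2)c1)[C@H](Sc1ccccc1)c1c(OCc2ccccc2)c2C[C@H](OCc3ccccc3)[C@@H](c3cc(OCc4ccccc4)c(OCc4ccccc4)c(OCc4ccccc4)c3)Oc2c(Br)c1OCc1ccccc1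
F3 | step 6 | (E)-3-(LU)-1-(ArB)prop-2-en-1-ol, both carbinol epimers | OC(c1cc(OCc2ccccc2)c(OCc2ccccc2)c(OCc2ccccc2)c1)/C=C/c1c(OCc2ccccc2)c2C[C@H](OCc3ccccc3)[C@@H](c3cc(OCc4ccccc4)c(OCc4ccccc4)c(OCc4ccccc4)c3)Oc2c(Br)c1OCc1ccccc1
F4 | step 8 | (R)-[(2R,3S)-3-(LU)oxiran-2-yl](ArB)methyl 4-nitrobenzoate | O=C(O[C@H](c1cc(OCc2ccccc2)c(OCc2ccccc2)c(OCc2ccccc2)c1)[C@@H]1O[C@H]1c1c(OCc2ccccc2)c2C[C@H](OCc3ccccc3)[C@@H](c3cc(OCc4ccccc4)c(OCc4ccccc4)c(OCc4ccccc4)c3)Oc2c(Br)c1OCc1ccccc1)c1ccc(cc1)[N+](=O)[O-]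
F5 | step 8 | (R)-[(2S,3S)-3-(LU)oxiran-2-yl](ArB)methanol, threo | O[C@H](c1cc(OCc2ccccc2)c(OCc2ccccc2)c(OCc2ccccc2)c1)[C@@H]1O[C@H]1c1c(OCc2ccccc2)c2C[C@H](OCc3ccccc3)[C@@H](c3cc(OCc4ccccc4)c(OCc4ccccc4)c(OCc4ccccc4)c3)Oc2c(Br)c1OCc1ccccc1
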